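**Plan**

Eudesmane numbering is used: ring A = C1–C5 and C10, ring B = C5–C10, C1′ = benzylic carbon, C11 = carbinol carbon on C7, C14/C15 = methyls on C10/C4.
Retrosynthesis cuts the three aryl O–H (as methyl ethers) and two formyl groups, then C4–O, C4=C15, C1′–aryl, C1=C1′ and C11–O, and finally the ring B bonds C6–C7 and C9–C10.
Forward: ring A comes from 3-methylcyclohex-2-enone with C6 put on C5 as a chloromethyl group; ring B is closed in one flask from a homoprenyl Grignard reagent (C7–C9, C11–C13); the C1 arm, the aryl group, C15 and the arene substituents follow.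
Enabling feature: the C4 carbonyl of ring A makes C10 (β-carbon) an acceptor and, once chloride has left C6, makes the exocyclic C6 an acceptor; the 1,3-spacing C10–C5–C6 matches C9–C8–C7 of the homoprenyl chain, whose C7=C11 alkene closes onto C6 and leaves the isopropenyl group that becomes the C11 carbinol.
Stereochemistry: C10 from a chiral copper catalyst; C7 from the chair of the ring B closure; C5 from α-face protonation, secured thermodynamically at step 11; C1′ and C1 from α-face additions anti to the C10 methyl; C4 from α-face oxygen capture.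

Key step: step 4

Remark: the sense of induction of the phosphoramidite ligand in step 4 would be found in one calibration run, which settles the choice of enantiomer.

Step 1
Reactants: 1 3-methylcyclohex-2-en-1-one
Product: 2 2-iodo-3-methylcyclohex-2-en-1-one
Conditions: I2, pyridine, CH2Cl2, 0 °C to rt
Reagents that add atoms: iodine [I][I]
Why: α-Iodination of an enone by conjugate addition of pyridine, iodination of the enolate and elimination should place the halogen on C5, where C6 is to be attached; no stereocentre is formed.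

Step 2
Reactants: 2 2-iodo-3-methylcyclohex-2-en-1-one
Product: 3 2-(hydroxymethyl)-3-methylcyclohex-2-en-1-one
Conditions: Bu3SnCH2OH, Pd(PPh3)4 (5 mol %), dioxane, 90 °C
Reagents that add atoms: (tributylstannyl)methanol OC[Sn](CCCC)(CCCC)CCCC
Why: Stille coupling of the electron-poor alkenyl iodide with the α-oxygenated stannane should transfer the hydroxymethyl group (C6) to C5; no stereocentre is formed.

Step 3
Reactants: 3 2-(hydroxymethyl)-3-methylcyclohex-2-en-1-one
Product: 4 2-(chloromethyl)-3-methylcyclohex-2-en-1-one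
Conditions: SOCl2, pyridine, Et2O, 0 °C
Reagents that add atoms: thionyl chloride ClS(Cl)=O
Why: Chlorodehydroxylation of the primary allylic alcohol in the presence of pyridine should proceed by SN2 displacement without allylic transposition, the conjugated enone also being the stable isomer.

Step 4
Reactants: 4 2-(chloromethyl)-3-methylcyclohex-2-en-1-one; 5 5-bromo-2-methylpent-2-ene
Product: 7 (4aR,7R,8aR)-4a-methyl-7-(prop-1-en-2-yl)octahydronaphthalen-1(2H)-one, via exocyclic enone 6 (not isolated)
Conditions: 5, Mg, Et2O (Grignard reagent, 1.3 equiv), added slowly to 4, CuBr·SMe2 (5 mol %), 1,1′-binaphthyl-2,2′-diyl N,N-bis(1-phenylethyl)phosphoramidite (10 mol %; axis and both centres of like configuration, ligand enantiomer chosen for (R)-6), CH2Cl2, −78 °C; then Me2AlCl (2.5 equiv), −78 to 0 °C, same flask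
Reagents that add atoms: none
Why: Proposed new method: the copper catalyst transfers the 4-methylpent-3-enyl group to C10, the β-carbon of the ring A enone, with loss of chloride from C6 (SN2′, equal to conjugate addition and β-elimination), which forms C9–C10 and unveils the exocyclic enone 6; Me2AlCl then binds the C4 carbonyl, the alkene carbon C7 adds to the enone terminus C6 (C6–C7) to give an aluminium enolate and a tertiary C11 cation, and a methyl proton is passed on, so that the second stage is in sum a conjugate ene reaction. The closest known reactions are the copper-catalysed asymmetric allylic alkylation of γ,γ-disubstituted allyl chlorides with Grignard reagents, the SN2′ reaction of organocopper reagents with 2-(halomethyl)- and 2-(acyloxymethyl)cycloalkenones, and Lewis acid promoted ene-type cyclisations of enones; the enantioselective SN2′ step that makes a quaternary centre on a 2-(chloromethyl)-3-methylcycloalkenone, and its coupling with the ene step in one flask, have not been shown. Ring B is closed only in the second stage, 6-endo-trig at the C5=C6 enone and exo with respect to the C7=C11 alkene (C11 stays outside the ring), through the single chair open to the tether, which lies on the face of ring A opposite to the C10 methyl. C10 is set by the chiral ligand on copper, which selects one face of the flat enone; C7 is set by the equatorial place of the C11 cation in that chair (isopropenyl cis to the angular methyl); C5 is set when the C4 enol is protonated from the α-face, anti to the axial methyl, and is open to later thermodynamic correction. The step needs attack at C10 (γ) and not at C6 (α) or at the carbonyl, which the soft copper nucleophile, slow addition at −78 °C and the polarisation of the enone should secure, and it needs C6–C7 and not C5–C7 bond formation, which follows from C6 being the electrophilic terminus of the exocyclic enone.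

Step 5
Reactants: 7 (4aR,7R,8aR)-4a-methyl-7-(prop-1-en-2-yl)octahydronaphthalen-1(2H)-one
Product: 8 (4aR,7R,8aR)-7-(2-hydroxypropan-2-yl)-4a-methyloctahydronaphthalen-1(2H)-one
Conditions: Co(acac)2 (20 mol %), PhSiH3, O2 (1 atm), THF, rt
Reagents that add atoms: oxygen O=O
Why: Mukaiyama hydration (hydrogen atom transfer, capture of the tertiary C11 radical by O2, reduction of the peroxide) should convert the 1,1-disubstituted alkene into the tertiary alcohol with Markovnikov selectivity and spare the saturated ketone; no new stereocentre.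

Step 6
Reactants: 8 (4aR,7R,8aR)-7-(2-hydroxypropan-2-yl)-4a-methyloctahydronaphthalen-1(2H)-one
Product: 10 (4aS,7R,8aR)-7-(2-hydroxypropan-2-yl)-4a-methyl-4a,5,6,7,8,8a-hexahydronaphthalen-1(4H)-one, via silyl enol ether 9 (not isolated)
Conditions: LiN(iPr)2 (2.3 equiv), Me3SiCl (2.5 equiv), THF, −78 °C; then Pd(OAc)2 (1.1 equiv), MeCN, rt; 1 M HCl work-up
Reagents that add atoms: none
Why: Saegusa–Ito oxidation: kinetic deprotonation should occur at the C3 methylene and not at the hindered C5 methine, so the enone forms between C2 and C3, while the C11 alkoxide is silylated in passing and freed on work-up.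

Step 7
Reactants: 10 (4aS,7R,8aR)-7-(2-hydroxypropan-2-yl)-4a-methyl-4a,5,6,7,8,8a-hexahydronaphthalen-1(4H)-one; 11 3-methylbutanal
Product: 13 (4aS,7R,8aR)-4-(1-hydroxy-3-methylbutyl)-7-(2-hydroxypropan-2-yl)-4a-methyl-4a,5,6,7,8,8a-hexahydronaphthalen-1(4H)-one (mixture of epimers at C1 and C1′), via silyl dienol ether 12 (not isolated)
Conditions: Me3SiOTf (2.5 equiv), Et3N, CH2Cl2, 0 °C to rt; volatiles removed; then 11, BF3·OEt2, CH2Cl2, −78 °C; 1 M HCl work-up
Reagents that add atoms: none
Why: Vinylogous Mukaiyama aldol reaction: the extended dienol ether should attack the activated aldehyde through its terminus C1, the only γ-position; the configurations at C1 and C1′ do not matter because both carbons become sp2 in step 8.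

Step 8
Reactants: 13 (4aS,7R,8aR)-4-(1-hydroxy-3-methylbutyl)-7-(2-hydroxypropan-2-yl)-4a-methyl-4a,5,6,7,8,8a-hexahydronaphthalen-1(4H)-one
Product: 15 (4E,4aR,7R,8aR)-7-(2-hydroxypropan-2-yl)-4a-methyl-4-(3-methylbutylidene)-4a,5,6,7,8,8a-hexahydronaphthalen-1(4H)-one, via acetate 14 (not isolated)
Conditions: Ac2O, DMAP (cat.), Et3N, CH2Cl2, 0 °C; then DBU, rt
Reagents that add atoms: none
Why: Selective acetylation of the secondary alcohol and vinylogous E1cB elimination (deprotonation at C1) should give the linear dienone, the E isomer with the isobutyl group turned away from the quaternary C10 being the stable one.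

Step 9
Reactants: 15 (4E,4aR,7R,8aR)-7-(2-hydroxypropan-2-yl)-4a-methyl-4-(3-methylbutylidene)-4a,5,6,7,8,8a-hexahydronaphthalen-1(4H)-one; 16 1,3,5-trimethoxybenzene
Product: 17 (4aR,7R,8aR)-7-(2-hydroxypropan-2-yl)-4a-methyl-4-[(1S)-3-methyl-1-(2,4,6-trimethoxyphenyl)butyl]-4a,5,6,7,8,8a-hexahydronaphthalen-1(2H)-one
Conditions: 16, n-BuLi, TMEDA, THF, 0 °C; CuI, −40 °C (lithium diarylcuprate, excess); 15, −78 to −30 °C; AcOH, −78 °C
Reagents that add atoms: none
Why: 1,6-Conjugate addition of the diarylcuprate should put the aryl group on the δ-carbon C1′ from the α-face of the flat E-configured exocyclic alkene, anti to the axial C10 methyl, which gives the 1′S centre; kinetic protonation of the dienolate at C3 leaves the C1=C2 double bond.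

Step 10
Reactants: 17 (4aR,7R,8aR)-7-(2-hydroxypropan-2-yl)-4a-methyl-4-[(1S)-3-methyl-1-(2,4,6-trimethoxyphenyl)butyl]-4a,5,6,7,8,8a-hexahydronaphthalen-1(2H)-one
Product: 18 (4S,4aS,7R,8aR)-7-(2-hydroxypropan-2-yl)-4a-methyl-4-[(1S)-3-methyl-1-(2,4,6-trimethoxyphenyl)butyl]octahydronaphthalen-1(2H)-one
Conditions: H2 (3 atm), Pd/C, EtOAc, rt
Reagents that add atoms: none
Why: Heterogeneous hydrogenation should deliver hydrogen to the trisubstituted C1=C2 alkene from the α-face, anti to the angular methyl, so that the arm at C1 ends β (equatorial); ketone and arene are not touched.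

Step 11
Reactants: 18 (4S,4aS,7R,8aR)-7-(2-hydroxypropan-2-yl)-4a-methyl-4-[(1S)-3-methyl-1-(2,4,6-trimethoxyphenyl)butyl]octahydronaphthalen-1(2H)-one
Product: 19 1β-[(1S)-3-methyl-1-(2,4,6-trimethoxyphenyl)butyl]-5α-eudesm-4(15)-en-11-ol
Conditions: Ph3PCH3Br, KOtBu, toluene, 80 °C
Reagents that add atoms: methyltriphenylphosphonium bromide C[P+](c1ccccc1)(c1ccccc1)c1ccccc1.[Br-]
Why: Wittig methylenation of the C4 ketone with excess ylide supplies C15; under the basic conditions C5 should rest in the trans-fused form, the only one in which the C1 and C7 substituents are both equatorial.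

Step 12
Reactants: 19 1β-[(1S)-3-methyl-1-(2,4,6-trimethoxyphenyl)butyl]-5α-eudesm-4(15)-en-11-ol
Product: 20 1β-[(1S)-3-methyl-1-(2,4,6-trimethoxyphenyl)butyl]-5α-eudesmane-4α,11-diol
Conditions: Co(acac)2 (20 mol %), PhSiH3, O2 (1 atm), THF, rt
Reagents that add atoms: oxygen O=O
Why: Mukaiyama hydration of the exocyclic alkene: the tertiary C4 radical should be captured by O2 on the α-face (equatorial), the β-face being screened by the syn-axial C10 methyl, which gives the 4α-hydroxy-4β-methyl carbinol.

Step 13
Reactants: 20 1β-[(1S)-3-methyl-1-(2,4,6-trimethoxyphenyl)butyl]-5α-eudesmane-4α,11-diol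
Product: 22 1β-[(1S)-1-(3,5-diformyl-2,4,6-trimethoxyphenyl)-3-methylbutyl]-5α-eudesmane-4α,11-diol, via amino alkoxide 21 (not isolated)
Conditions: n-BuLi (3.3 equiv), TMEDA, THF, 0 °C; DMF (1.1 equiv), −78 to 0 °C; n-BuLi (1.5 equiv), 0 °C; DMF (3 equiv); then 1 M HCl
Reagents that add atoms: N,N-dimethylformamide CN(C)C=O
Why: Directed ortho-lithiation between two methoxy groups followed by formylation, run twice in one flask with the first formyl group held as its lithium α-amino alkoxide, should install both aldehydes without Lewis acid, so the two tertiary alkoxides survive.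

Step 14
Reactants: 22 1β-[(1S)-1-(3,5-diformyl-2,4,6-trimethoxyphenyl)-3-methylbutyl]-5α-eudesmane-4α,11-diol
Product: 23 target
Conditions: NaSEt, DMF, 110 °C; then dilute HCl
Reagents that add atoms: none
Why: Nucleophilic demethylation (SN2 at methyl) of aryl methyl ethers that stand ortho and para to formyl groups should free the three phenols under basic conditions that spare the tertiary alcohols and all stereocentres.

**Compound list**

1 | 3-methylcyclohex-2-en-1-one | CC1=CC(=O)CCC1 | starting material
2 | 2-iodo-3-methylcyclohex-2-en-1-one | CC1=C(I)C(=O)CCC1 | intermediate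
3 | 2-(hydroxymethyl)-3-methylcyclohex-2-en-1-one | CC1=C(CO)C(=O)CCC1 | intermediate
4 | 2-(chloromethyl)-3-methylcyclohex-2-en-1-one | CC1=C(CCl)C(=O)CCC1 | intermediate
5 | 5-bromo-2-methylpent-2-ene | CC(C)=CCCBr | starting material
6 | (3R)-3-methyl-2-methylidene-3-(4-methylpent-3-en-1-yl)cyclohexan-1-one | CC(C)=CCC[C@@]1(C)CCCC(=O)C1=C | intermediate
7 | (4aR,7R,8aR)-4a-methyl-7-(prop-1-en-2-yl)octahydronaphthalen-1(2H)-one (trans-fused, isopropenyl cis to the angular methyl) | C1CCC(=O)[C@@H]2C[C@H](C(C)=C)CC[C@]21C | intermediate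
8 | (4aR,7R,8aR)-7-(2-hydroxypropan-2-yl)-4a-methyloctahydronaphthalen-1(2H)-one | C1CCC(=O)[C@@H]2C[C@H](C(C)(C)O)CC[C@]21C | intermediate
9 | bis(trimethylsilyl) derivative of 8 (C3=C4 silyl enol ether, C11 silyl ether) | C1CC=C(O[Si](C)(C)C)[C@@H]2C[C@H](C(C)(C)O[Si](C)(C)C)CC[C@]21C | intermediate
10 | (4aS,7R,8aR)-7-(2-hydroxypropan-2-yl)-4a-methyl-4a,5,6,7,8,8a-hexahydronaphthalen-1(4H)-one | C1C=CC(=O)[C@@H]2C[C@H](C(C)(C)O)CC[C@]21C | intermediate
11 | 3-methylbutanal | CC(C)CC=O | starting material
12 | extended trimethylsilyl dienol ether of 10 (C1=C2–C3=C4–OSiMe3, C11 silyl ether) | C1=CC=C(O[Si](C)(C)C)[C@@H]2C[C@H](C(C)(C)O[Si](C)(C)C)CC[C@]21C | intermediate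
13 | (4aS,7R,8aR)-4-(1-hydroxy-3-methylbutyl)-7-(2-hydroxypropan-2-yl)-4a-methyl-4a,5,6,7,8,8a-hexahydronaphthalen-1(4H)-one, epimers at C1 and C1′ | CC(C)CC(O)C1C=CC(=O)[C@@H]2C[C@H](C(C)(C)O)CC[C@]21C | intermediate
14 | acetate of the secondary alcohol of 13 | CC(C)CC(OC(C)=O)C1C=CC(=O)[C@@H]2C[C@H](C(C)(C)O)CC[C@]21C | intermediate
15 | (4E,4aR,7R,8aR)-7-(2-hydroxypropan-2-yl)-4a-methyl-4-(3-methylbutylidene)-4a,5,6,7,8,8a-hexahydronaphthalen-1(4H)-one | CC(C)C/C=C1\C=CC(=O)[C@@H]2C[C@H](C(C)(C)O)CC[C@]21C | intermediate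
16 | 1,3,5-trimethoxybenzene | COc1cc(OC)cc(OC)c1 | starting material
17 | (4aR,7R,8aR)-7-(2-hydroxypropan-2-yl)-4a-methyl-4-[(1S)-3-methyl-1-(2,4,6-trimethoxyphenyl)butyl]-4a,5,6,7,8,8a-hexahydronaphthalen-1(2H)-one | CC(C)C[C@H](c1c(OC)cc(OC)cc1OC)C1=CCC(=O)[C@@H]2C[C@H](C(C)(C)O)CC[C@]21C | intermediate
18 | (4S,4aS,7R,8aR)-7-(2-hydroxypropan-2-yl)-4a-methyl-4-[(1S)-3-methyl-1-(2,4,6-trimethoxyphenyl)butyl]octahydronaphthalen-1(2H)-one | CC(C)C[C@H](c1c(OC)cc(OC)cc1OC)[C@@H]1CCC(=O)[C@@H]2C[C@H](C(C)(C)O)CC[C@]21C | intermediate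
19 | 1β-[(1S)-3-methyl-1-(2,4,6-trimethoxyphenyl)butyl]-5α-eudesm-4(15)-en-11-ol (7β-hydroxyisopropyl, 10β-methyl) | CC(C)C[C@H](c1c(OC)cc(OC)cc1OC)[C@@H]1CCC(=C)[C@@H]2C[C@H](C(C)(C)O)CC[C@]21C | intermediate
20 | 1β-[(1S)-3-methyl-1-(2,4,6-trimethoxyphenyl)butyl]-5α-eudesmane-4α,11-diol (4β-methyl) | CC(C)C[C@H](c1c(OC)cc(OC)cc1OC)[C@@H]1CC[C@@](C)(O)[C@@H]2C[C@H](C(C)(C)O)CC[C@]21C | intermediate
21 | lithium α-amino alkoxide from the first formylation of 20 (both tertiary alcohols as lithium alkoxides) | CC(C)C[C@H](c1c(OC)c(C(O[Li])N(C)C)c(OC)cc1OC)[C@@H]1CC[C@@](C)(O[Li])[C@@H]2C[C@H](C(C)(C)O[Li])CC[C@]21C | intermediate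
22 | 1β-[(1S)-1-(3,5-diformyl-2,4,6-trimethoxyphenyl)-3-methylbutyl]-5α-eudesmane-4α,11-diol | CC(C)C[C@H](c1c(OC)c(C=O)c(OC)c(C=O)c1OC)[C@@H]1CC[C@@](C)(O)[C@@H]2C[C@H](C(C)(C)O)CC[C@]21C | intermediate
23 | target | CC(C)C[C@H](c1c(O)c(C=O)c(O)c(C=O)c1O)[C@@H]1CC[C@@](C)(O)[C@@H]2C[C@H](C(C)(C)O)CC[C@]21C | target

**Step count and risks**

Total step count: 14. Longest linear sequence: 14 steps (from 1).

Steps most likely to fail:

Step 4. The organometallic may attack the carbonyl or C6 (α-substitution) instead of C10, the catalyst may discriminate the enone faces poorly, and the C11 cation may be captured by chloride instead of losing a proton. The fallback sets out from 1 and returns at 7 with known reactions, making the two bonds in separate operations. Copper-catalysed asymmetric conjugate addition of the Grignard reagent from 5 to 1 (Cu(OTf)2, chiral N-heterocyclic carbene ligand, Et2O, −30 °C), with the magnesium enolate trapped by N,N-dimethylmethyleneiminium iodide, would give the Mannich base (3R)-2-[(dimethylamino)methyl]-3-methyl-3-(4-methylpent-3-en-1-yl)cyclohexan-1-one F1. Iodomethane would give the quaternary ammonium iodide F2, DBU would eliminate trimethylamine to give 6, now isolated, and Me2AlCl in CH2Cl2 would close ring B to 7.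

Step 7. The dienol ether may react through C3 (α) or not at all at the neopentyl terminus C1, or silylation may go toward C5. The fallback sets out from 10 and returns at 15. The dienol ether 12 would be treated with trimethyl orthoformate and BF3·OEt2, the smallest carbon electrophile, to give the C1-(dimethoxymethyl) enone F3. Aqueous acid would give the vinylogous formyl compound as its enol, the C1-hydroxymethylene dienone F4, and 4-methylbenzenesulfonyl chloride with Et3N would give the enol sulfonate F5. Lithium bis(2-methylpropyl)cuprate would then give 15 by addition–elimination at C1′.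

Step 9. Transfer of the doubly ortho-substituted aryl group from copper may be slow, and 1,4-addition at C2 or poor facial selection may intervene. The fallback sets out from 15 and returns at 17. Ortho-selective Friedel–Crafts-type 1,6-addition of 3,5-dimethoxyphenol as its bromomagnesium phenoxide (EtMgBr, toluene, then 15, 60 °C) would give the phenol (4aR,7R,8aR)-4-[(1S)-1-(2-hydroxy-4,6-dimethoxyphenyl)-3-methylbutyl]-7-(2-hydroxypropan-2-yl)-4a-methyl-4a,5,6,7,8,8a-hexahydronaphthalen-1(2H)-one F6. O-Methylation with iodomethane and K2CO3 in acetone would give 17.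

Further compounds
F1 | step 4 | (3R)-2-[(dimethylamino)methyl]-3-methyl-3-(4-methylpent-3-en-1-yl)cyclohexan-1-one (epimers at C2) | CC(C)=CCC[C@@]1(C)CCCC(=O)C1CN(C)C
F2 | step 4 | trimethylammonium iodide derived from F1 | CC(C)=CCC[C@@]1(C)CCCC(=O)C1C[N+](C)(C)C.[I-]
F3 | step 7 | (4aS,7R,8aR)-4-(dimethoxymethyl)-7-(2-hydroxypropan-2-yl)-4a-methyl-4a,5,6,7,8,8a-hexahydronaphthalen-1(4H)-one (epimers at C1) | COC(OC)C1C=CC(=O)[C@@H]2C[C@H](C(C)(C)O)CC[C@]21C
F4 | step 7 | (4aR,7R,8aR)-4-(hydroxymethylidene)-7-(2-hydroxypropan-2-yl)-4a-methyl-4a,5,6,7,8,8a-hexahydronaphthalen-1(4H)-one | O/C=C1\C=CC(=O)[C@@H]2C[C@H](C(C)(C)O)CC[C@]21C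
F5 | step 7 | 4-methylbenzenesulfonate of the enol F4 | Cc1ccc(cc1)S(=O)(=O)O/C=C1\C=CC(=O)[C@@H]2C[C@H](C(C)(C)O)CC[C@]21C
F6 | step 9 | (4aR,7R,8aR)-4-[(1S)-1-(2-hydroxy-4,6-dimethoxyphenyl)-3-methylbutyl]-7-(2-hydroxypropan-2-yl)-4a-methyl-4a,5,6,7,8,8a-hexahydronaphthalen-1(2H)-one | CC(C)C[C@H](c1c(O)cc(OC)cc1OC)C1=CCC(=O)[C@@H]2C[C@H](C(C)(C)O)CC[C@]21C
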